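**Retrosynthetic overview**

1. The silyl ether of the target is cut at two bonds at once: the lactone bond O2–C3 and the first side-chain bond C1'–C2'. This gives 2,4-dimethoxy-6-vinylbenzoic acid and a (12S)-12-silyloxytridecyl radical, the latter delivered with loss of CO2 from the diacyl peroxide of (13S)-13-silyloxytetradecanoic acid.
2. In the forward direction, a copper/bisoxazoline-catalysed enantioselective radical alkylative lactonisation joins the fragments, closes ring B (the γ-lactone C1–O2–C3–C3a–C7a) and sets C3. Ring A is bought, so ring B is the only ring made.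
3. Enabling feature: C1 and C3 sit on the adjacent ring-A atoms C7a and C3a, so a radical at benzylic C3 is held five atoms from the carboxylate oxygen, and the C3–C1' bond is the former vinyl bond of a styrene. The 5- and 7-methoxy groups are para/ortho to C7a (electron-rich carboxylate) and meta to C3a (no effect on the radical).
4. Vinyl acid: 1-bromo-3,5-dimethoxybenzene, by formylation, Suzuki vinylation and aldehyde oxidation.
5. Peroxide: (S)-propylene oxide (source of C13') and undec-10-enyl Grignard, then silylation, hydroboration–oxidation, oxidation to the acid and peroxide formation. Desilylation ends the route.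

Key step: step 9

Remark: the absolute sense of induction of the copper/bisoxazoline catalyst for this secondary benzylic radical is not established; the ligand enantiomer that favours the (3S)-lactone would be used.

**Route**

Step 1
Reactants: 1 1-bromo-3,5-dimethoxybenzene
Product: 3 2-bromo-4,6-dimethoxybenzaldehyde, via iminium chloride 2 (not isolated)
Conditions: POCl3, DMF, 0 °C to 100 °C; then H2O
Reagents that add atoms: N,N-dimethylformamide, CN(C)C=O; water, O
Why: Vilsmeier–Haack formylation, in which the chloroiminium ion should attack the ring carbon para to one methoxy group and ortho to the other (next to bromine) rather than the more hindered carbon between the two methoxy groups, and hydrolysis of iminium salt 2 releases the aldehyde.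

Step 2
Reactants: 3 2-bromo-4,6-dimethoxybenzaldehyde; 4 vinylboronic acid pinacol ester
Product: 5 2,4-dimethoxy-6-vinylbenzaldehyde
Conditions: PdCl2(dppf) (3 mol %), K2CO3, 1,4-dioxane/H2O, 85 °C
Reagents that add atoms: none
Why: Suzuki–Miyaura coupling, in which the C–Br bond activated by the ortho formyl group adds to zerovalent palladium and the vinyl group is transferred from the carbonate-activated boronate, the aldehyde being inert under these conditions.

Step 3
Reactants: 5 2,4-dimethoxy-6-vinylbenzaldehyde
Product: 6 2,4-dimethoxy-6-vinylbenzoic acid
Conditions: NaClO2, NaH2PO4, 2-methyl-2-butene (20 equiv), t-BuOH/H2O, 0 °C to rt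
Reagents that add atoms: NaClO2 (sodium chlorite), [Na+].[O-]Cl=O
Why: Pinnick oxidation, in which chlorous acid converts the aldehyde into the acid without touching the alkene, and the large excess of 2-methyl-2-butene should trap the hypochlorous acid that would otherwise attack the vinyl group or the electron-rich ring.

Step 4
Reactants: 7 11-bromoundec-1-ene; 8 (S)-propylene oxide
Product: 10 (2S)-tetradec-13-en-2-ol, via undec-10-enylmagnesium bromide 9 (not isolated)
Conditions: Mg, THF, rt; then CuI (10 mol %), 8, THF, −30 °C to 0 °C; aq. NH4Cl
Reagents that add atoms: none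
Why: Copper-catalysed ring opening of a terminal epoxide by a Grignard reagent, in which attack occurs in an SN2 manner at the unsubstituted epoxide carbon, so the stereocentre of 8 is not touched and becomes the (S)-carbinol C13' of the target.

Step 5
Reactants: 10 (2S)-tetradec-13-en-2-ol
Product: 11 tert-butyldimethyl[(2S)-tetradec-13-en-2-yloxy]silane
Conditions: TBSCl, imidazole, DMF, rt
Reagents that add atoms: tert-butyldimethylsilyl chloride, CC(C)(C)[Si](C)(C)Cl
Why: Standard silylation of a secondary alcohol with imidazole activation, chosen because the silyl ether should survive the borane, oxoammonium, peroxide and radical conditions that follow and can be removed without base at the end.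

Step 6
Reactants: 11 tert-butyldimethyl[(2S)-tetradec-13-en-2-yloxy]silane
Product: 13 (13S)-13-(tert-butyldimethylsilyloxy)tetradecan-1-ol, via B-alkyl-9-BBN adduct 12 (not isolated)
Conditions: 9-BBN, THF, 0 °C to rt; then NaOH, H2O2, 0 °C to rt
Reagents that add atoms: hydrogen peroxide, OO
Why: Brown hydroboration–oxidation, in which 9-BBN places boron on the terminal carbon of the monosubstituted alkene with high anti-Markovnikov selectivity and alkaline peroxide replaces boron by hydroxyl, the silyl ether being stable to both.

Step 7
Reactants: 13 (13S)-13-(tert-butyldimethylsilyloxy)tetradecan-1-ol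
Product: 15 (13S)-13-(tert-butyldimethylsilyloxy)tetradecanoic acid, via aldehyde 14 (not isolated)
Conditions: TEMPO (20 mol %), PhI(OAc)2 (2.2 equiv), MeCN/H2O, rt
Reagents that add atoms: water, O
Why: Oxoammonium (TEMPO/PhI(OAc)2) oxidation, in which the primary alcohol is oxidised to aldehyde 14 and its hydrate is oxidised further to the acid in the aqueous medium under near-neutral conditions that should leave the secondary silyl ether intact.

Step 8
Reactants: 15 (13S)-13-(tert-butyldimethylsilyloxy)tetradecanoic acid (two equivalents)
Product: 17 bis[(13S)-13-(tert-butyldimethylsilyloxy)tetradecanoyl] peroxide, via peroxy acid 16 (not isolated)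
Conditions: DCC (1.05 equiv), 30 % aq. H2O2 (0.55 equiv), DMAP (5 mol %), CH2Cl2, −15 °C to 0 °C
Reagents that add atoms: hydrogen peroxide, OO
Why: Carbodiimide-mediated acylation of hydrogen peroxide (Steglich-type activation), in which the activated acid is intercepted by H2O2 to give peroxy acid 16 and this is acylated by a second activated acid to the symmetrical diacyl peroxide, a standard preparation of long-chain aliphatic diacyl peroxides.

Step 9
Reactants: 6 2,4-dimethoxy-6-vinylbenzoic acid; 17 bis[(13S)-13-(tert-butyldimethylsilyloxy)tetradecanoyl] peroxide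
Product: 20 (3S)-3-[(13S)-13-(tert-butyldimethylsilyloxy)tetradecyl]-5,7-dimethoxy-2-benzofuran-1(3H)-one, via primary alkyl radical 18 (not isolated), via benzylic radical 19 (not isolated)
Conditions: Cu(MeCN)4PF6 (10 mol %), t-Bu-BOX (12 mol %, enantiomer chosen for (3S)-20), MTBE, 0 °C to rt; 6 (1.5 equiv), 17 (1.0 equiv) added slowly
Reagents that add atoms: none
Why: Proposed new method: monovalent copper should reduce peroxide 17 by single-electron transfer to a divalent copper carboxylate and an acyloxy radical that loses CO2 to give primary radical 18, which adds to the unsubstituted vinyl carbon of 6 to give benzylic radical 19; 19 is then captured by the chiral divalent copper centre that carries its own carboxylate, and C–O reductive elimination from the resulting six-membered trivalent copper metallacycle forms the O2–C3 bond and returns monovalent copper. The closest known reaction type is the copper/bisoxazoline-catalysed enantioselective radical oxyalkylation (carbolactonisation) of alkenoic acids with aliphatic diacyl peroxides, established for 1,1-disubstituted alkenes that give fully substituted lactone carbons, together with copper-catalysed enantioselective acyloxylation of secondary benzylic radicals; the new element is the intramolecular capture of a secondary benzylic radical to give a tertiary C3–H stereocentre. Ring B (C1–O2–C3–C3a–C7a) closes in a formally 5-exo-trig sense, the carboxylate oxygen bonding to the trigonal benzylic carbon that was the internal alkene carbon. The C3 stereocentre is set under catalyst control by the twofold-symmetric t-Bu-BOX ligand, which differentiates the two faces of planar radical 19 in the C–O bond-forming event, while the remote (S)-carbinol centre is a spectator. The step needs regioselective radical addition (secured by formation of the ring-A-stabilised benzylic radical from the terminal CH2), C–O coupling in preference to radical dimerisation or β-hydride loss (secured by the ortho carboxylate held on copper five atoms from C3), and addition of 18 to the alkene rather than its capture by copper (secured by excess 6, low catalyst loading and slow addition of 17).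

Step 10
Reactants: 20 (3S)-3-[(13S)-13-(tert-butyldimethylsilyloxy)tetradecyl]-5,7-dimethoxy-2-benzofuran-1(3H)-one
Product: 21 (3S)-3-[(13S)-13-hydroxytetradecyl]-5,7-dimethoxy-2-benzofuran-1(3H)-one
Conditions: HF·pyridine, THF, 0 °C to rt
Reagents that add atoms: none
Why: Fluoride-mediated desilylation driven by the strong Si–F bond, under weakly acidic conditions to which the lactone and the C3–H stereocentre are stable, so no ring opening or epimerisation is expected.

**Compound list**

1 | 1-bromo-3,5-dimethoxybenzene | COc1cc(OC)cc(Br)c1 | starting material
2 | N-[(2-bromo-4,6-dimethoxyphenyl)methylidene]-N-methylmethanaminium chloride | COc1cc(OC)c(C=[N+](C)C)c(Br)c1.[Cl-] | intermediate (not isolated)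
3 | 2-bromo-4,6-dimethoxybenzaldehyde | COc1cc(OC)c(C=O)c(Br)c1 | intermediate
4 | vinylboronic acid pinacol ester (4,4,5,5-tetramethyl-2-vinyl-1,3,2-dioxaborolane) | C=CB1OC(C)(C)C(C)(C)O1 | starting material
5 | 2,4-dimethoxy-6-vinylbenzaldehyde | COc1cc(OC)c(C=O)c(C=C)c1 | intermediate
6 | 2,4-dimethoxy-6-vinylbenzoic acid | COc1cc(OC)c(C(=O)O)c(C=C)c1 | intermediate
7 | 11-bromoundec-1-ene | C=CCCCCCCCCCBr | starting material
8 | (S)-propylene oxide ((2S)-2-methyloxirane) | C[C@H]1CO1 | starting material
9 | undec-10-enylmagnesium bromide | C=CCCCCCCCCC[Mg]Br | intermediate (not isolated)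
10 | (2S)-tetradec-13-en-2-ol | C[C@H](O)CCCCCCCCCCC=C | intermediate
11 | tert-butyldimethyl[(2S)-tetradec-13-en-2-yloxy]silane | C[C@H](O[Si](C)(C)C(C)(C)C)CCCCCCCCCCC=C | intermediate
12 | 9-[(13S)-13-(tert-butyldimethylsilyloxy)tetradecyl]-9-borabicyclo[3.3.1]nonane | C[C@H](O[Si](C)(C)C(C)(C)C)CCCCCCCCCCCCB1C2CCCC1CCC2 | intermediate (not isolated)
13 | (13S)-13-(tert-butyldimethylsilyloxy)tetradecan-1-ol | C[C@H](O[Si](C)(C)C(C)(C)C)CCCCCCCCCCCCO | intermediate
14 | (13S)-13-(tert-butyldimethylsilyloxy)tetradecanal | C[C@H](O[Si](C)(C)C(C)(C)C)CCCCCCCCCCCC=O | intermediate (not isolated)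
15 | (13S)-13-(tert-butyldimethylsilyloxy)tetradecanoic acid | C[C@H](O[Si](C)(C)C(C)(C)C)CCCCCCCCCCCC(=O)O | intermediate
16 | (13S)-13-(tert-butyldimethylsilyloxy)tetradecaneperoxoic acid | C[C@H](O[Si](C)(C)C(C)(C)C)CCCCCCCCCCCC(=O)OO | intermediate (not isolated)
17 | bis[(13S)-13-(tert-butyldimethylsilyloxy)tetradecanoyl] peroxide | C[C@H](O[Si](C)(C)C(C)(C)C)CCCCCCCCCCCC(=O)OOC(=O)CCCCCCCCCCC[C@H](C)O[Si](C)(C)C(C)(C)C | intermediate
18 | (12S)-12-(tert-butyldimethylsilyloxy)tridecyl radical | [CH2]CCCCCCCCCC[C@H](C)O[Si](C)(C)C(C)(C)C | intermediate (not isolated)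
19 | (14S)-14-(tert-butyldimethylsilyloxy)-1-(2-carboxy-3,5-dimethoxyphenyl)pentadecyl radical | COc1cc(OC)c(C(=O)O)c([CH]CCCCCCCCCCCC[C@H](C)O[Si](C)(C)C(C)(C)C)c1 | intermediate (not isolated)
20 | (3S)-3-[(13S)-13-(tert-butyldimethylsilyloxy)tetradecyl]-5,7-dimethoxy-2-benzofuran-1(3H)-one | COc1cc(OC)c2c(c1)[C@H](CCCCCCCCCCCC[C@H](C)O[Si](C)(C)C(C)(C)C)OC2=O | intermediate
21 | (3S)-3-[(13S)-13-hydroxytetradecyl]-5,7-dimethoxy-2-benzofuran-1(3H)-one | COc1cc(OC)c2c(c1)[C@H](CCCCCCCCCCCC[C@H](C)O)OC2=O | target

**Step count and risks**

Total step count: 10. Longest linear sequence: 7 steps (steps 4 to 10); steps 1 to 3 form the second branch.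

Steps most likely to fail:

1. Step 9 (proposed new method). The process at risk is insufficient facial discrimination when the secondary benzylic radical is captured, which would give the C3 epimer; this is hard to separate because the second stereocentre is remote. A second risk is diversion of the alkyl radical to copper-mediated ester formation before it adds to the alkene. The fallback uses known chemistry only, sets out from 6 and 13 and comes back to the route at 20. Acid 6 would be esterified (MeI, K2CO3, DMF) to methyl 2,4-dimethoxy-6-vinylbenzoate F1, and the vinyl group of F1 cleaved (OsO4 cat., NaIO4, 2,6-lutidine, dioxane/H2O; Lemieux–Johnson) to methyl 2-formyl-4,6-dimethoxybenzoate F2. In parallel, 13 would be converted (I2, PPh3, imidazole) into tert-butyl{[(2S)-14-iodotetradecan-2-yl]oxy}dimethylsilane F3 and then, by iodine–zinc exchange (Et2Zn, CuI cat., removal of volatiles), into bis[(13S)-13-(tert-butyldimethylsilyloxy)tetradecyl]zinc F4. Catalytic enantioselective addition of F4 to F2 (Ti(OiPr)4, chiral trans-1,2-bis(trifluoromethanesulfonamido)cyclohexane, toluene, −20 °C, ligand enantiomer chosen for the (S)-carbinol) should give methyl 2-[(1S,14S)-14-(tert-butyldimethylsilyloxy)-1-hydroxypentadecyl]-4,6-dimethoxybenzoate F5. F5 should lactonise with loss of methanol on acidic work-up to give 20. In this fallback C3 is set by a two-electron carbonyl addition and ring B closes by acyl substitution.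

2. Step 3. The process at risk is addition of hypochlorous acid to the vinyl group and chlorination of the electron-rich ring if the scavenger does not keep pace. The fallback sets out from 3 and comes back at 6, with the oxidation done before the alkene is present and without a chlorine-based oxidant. Aldehyde 3 would be oxidised (KMnO4, acetone/H2O, rt) to 2-bromo-4,6-dimethoxybenzoic acid F6. F6 would then be vinylated with 4 under Suzuki–Miyaura conditions (PdCl2(dppf), K2CO3 with one extra equivalent, dioxane/H2O) to give 6.

3. Step 8. The process at risk is rearrangement of the carbodiimide-activated acid to an unreactive N-acylurea, and loss of the peroxide by decomposition during concentration. The fallback sets out from 15 and comes back at 17. Acid 15 would be converted under neutral conditions (1-chloro-N,N,2-trimethylprop-1-en-1-amine, CH2Cl2, 0 °C) into (13S)-13-(tert-butyldimethylsilyloxy)tetradecanoyl chloride F7. F7 would be treated with urea–hydrogen peroxide and pyridine at 0 °C (acyl chloride/peroxide route) to give 17, which would be used as a solution without full concentration.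

**Further compounds**

F1 | step 9 | methyl 2,4-dimethoxy-6-vinylbenzoate | COC(=O)c1c(OC)cc(OC)cc1C=C
F2 | step 9 | methyl 2-formyl-4,6-dimethoxybenzoate | COC(=O)c1c(OC)cc(OC)cc1C=O
F3 | step 9 | tert-butyl{[(2S)-14-iodotetradecan-2-yl]oxy}dimethylsilane | C[C@H](O[Si](C)(C)C(C)(C)C)CCCCCCCCCCCCI
F4 | step 9 | bis[(13S)-13-(tert-butyldimethylsilyloxy)tetradecyl]zinc | C[C@H](O[Si](C)(C)C(C)(C)C)CCCCCCCCCCCC[Zn]CCCCCCCCCCCC[C@H](C)O[Si](C)(C)C(C)(C)C
F5 | step 9 | methyl 2-[(1S,14S)-14-(tert-butyldimethylsilyloxy)-1-hydroxypentadecyl]-4,6-dimethoxybenzoate | COC(=O)c1c(OC)cc(OC)cc1[C@@H](O)CCCCCCCCCCCC[C@H](C)O[Si](C)(C)C(C)(C)C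
F6 | step 3 | 2-bromo-4,6-dimethoxybenzoic acid | COc1cc(OC)c(C(=O)O)c(Br)c1
F7 | step 8 | (13S)-13-(tert-butyldimethylsilyloxy)tetradecanoyl chloride | C[C@H](O[Si](C)(C)C(C)(C)C)CCCCCCCCCCCC(Cl)=O
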